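**Retrosynthetic overview**
1. Late stage: the butenolide comes from acrylate ring-closing metathesis after a catalyst-controlled allylboration of a C11 aldehyde; C4=C18 comes from methylenation of a C4 ketone; the C6, C7 and C8 oxygens come from a C7=C8 alkene (allylic oxidation, α-face dihydroxylation, hydroxyl-directed reduction).
2. Key disconnection: C1–C10 and C5–C10. A monocyclic cyclopentanone (ring-A precursor C1–C2–C3–C4–C5) carries on C5 the tether C6–C7=C8–C9–C10(=N2). Intramolecular diazoalkane insertion puts C10 between C1 and C5, so ring A grows from five to six atoms while ring B closes.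
3. Enabling feature: the C1 ketone is flanked by the quaternary C5, and C5 is tied to the diazo carbon C10 through the (Z)-C7=C8 alkene and the quaternary C9. This holds C10 over C1 and places the C1–C5 bond anti to the departing N2.
4. Precursor: 2-methylcyclopentane-1,3-dione is allylated (Tsuji–Trost) with a (Z)-allylic acetate and desymmetrised by transfer hydrogenation (sets C5). C9 comes from Sharpless epoxidation and a siloxymethyl 1,2-shift; the Z geometry is locked by lactone ring-closing metathesis.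
5. Ring order: cyclopentane (purchased) → rings A and B together (step 16) → butenolide (step 33).

Key step: step 16

Remark: clerodane locants are used for all intermediates (ring A = C1–C5, C10; ring B = C5–C10; C17 on C8, C18 on C4, C19 on C5, C20 on C9, C11–C16 side chain). β is the face of the C5 methyl (C19), α the opposite face. The C4 carbinol configuration from step 12 (hydride anti to the side chain) is assumed; it is erased in step 25.

Step 1
Reactants: 1 3-methylbut-3-en-2-one; 2 triethyl phosphonoacetate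
Product: 3 ethyl (2E)-3,4-dimethylpenta-2,4-dienoate
Conditions: NaH, THF, 0 °C to reflux; (2E) isomer separated by chromatography
Reagents that add atoms: none
Why: Horner–Wadsworth–Emmons olefination of the methyl ketone should place the ester trans to the larger isopropenyl group, giving mainly the (2E)-dienoate.

Step 2
Reactants: 3 ethyl (2E)-3,4-dimethylpenta-2,4-dienoate
Product: 4 (2E)-3,4-dimethylpenta-2,4-dien-1-ol
Conditions: i-Bu2AlH (2.2 equiv), CH2Cl2, −78 °C
Reagents that add atoms: none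
Why: 1,2-reduction of the conjugated ester by the aluminium hydride gives the allylic alcohol and leaves the diene intact.

Step 3
Reactants: 4 (2E)-3,4-dimethylpenta-2,4-dien-1-ol
Product: 5 [(2S,3S)-3-methyl-3-(prop-1-en-2-yl)oxiran-2-yl]methanol
Conditions: Ti(OiPr)4 (10 mol %), L-(+)-diethyl tartrate (12 mol %), t-BuOOH, 4 Å MS, CH2Cl2, −20 °C
Reagents that add atoms: tert-butyl hydroperoxide, CC(C)(C)OO
Why: Sharpless asymmetric epoxidation oxidises only the allylic-alcohol double bond, and by analogy with other (E)-3-methyl-2-alken-1-ols the L-(+)-tartrate ligand should give the (2S,3S) epoxide that later fixes C9.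

Step 4
Reactants: 5 [(2S,3S)-3-methyl-3-(prop-1-en-2-yl)oxiran-2-yl]methanol
Product: 6 tert-butyl(dimethyl){[(2S,3S)-3-methyl-3-(prop-1-en-2-yl)oxiran-2-yl]methoxy}silane
Conditions: TBSCl, imidazole, DMF, 0 °C
Reagents that add atoms: tert-butyl(chloro)dimethylsilane, CC(C)(C)[Si](C)(C)Cl
Why: Standard silylation of the primary alcohol provides the epoxy silyl ether required for the rearrangement.

Step 5
Reactants: 6 epoxy silyl ether
Product: 7 (2S)-2-({[tert-butyl(dimethyl)silyl]oxy}methyl)-2,3-dimethylbut-3-enal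
Conditions: MeAl(OC6H2-2,6-tBu2-4-Br)2 (20 mol %), CH2Cl2, −78 °C
Reagents that add atoms: none
Why: Organoaluminium-promoted semipinacol rearrangement of the 2,3-epoxy silyl ether: ionisation at the tertiary allylic epoxide carbon and anti 1,2-shift of the siloxymethyl group give the β-siloxy aldehyde with inversion at the migration terminus, which becomes quaternary C9 (C10 = CHO, C11 = CH2OTBS).

Step 6
Reactants: 7 aldehyde
Product: 8 (2S)-2-({[tert-butyl(dimethyl)silyl]oxy}methyl)-2,3-dimethylbut-3-enoic acid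
Conditions: NaClO2, NaH2PO4, 2-methylbut-2-ene, t-BuOH/H2O, 0 °C to 23 °C
Reagents that add atoms: sodium chlorite, [Na+].[O-]Cl=O
Why: Pinnick oxidation converts the non-enolisable aldehyde into the acid while the scavenger protects the alkene from hypochlorite.

Step 7
Reactants: 8 acid; 9 allyl bromide
Product: 10 prop-2-en-1-yl (2S)-2-({[tert-butyl(dimethyl)silyl]oxy}methyl)-2,3-dimethylbut-3-enoate
Conditions: K2CO3, DMF, 23 °C
Reagents that add atoms: none
Why: O-alkylation of the carboxylate (SN2) installs the allyl group that supplies C6 and C7.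

Step 8
Reactants: 10 allyl ester
Product: 11 (3S)-3-({[tert-butyl(dimethyl)silyl]oxy}methyl)-3,4-dimethyl-3,6-dihydro-2H-pyran-2-one
Conditions: second-generation Grubbs catalyst RuCl2(=CHPh)(PCy3)(H2IMes) (5 mol %), toluene, 80 °C
Reagents that add atoms: none
Why: Ring-closing metathesis of the allyl ester onto the isopropenyl group gives the six-membered lactone, whose ring locks C7=C8 in the Z geometry (C6 and C9 cis).

Step 9
Reactants: 11 lactone
Product: 12 (2R,3Z)-2-({[tert-butyl(dimethyl)silyl]oxy}methyl)-2,3-dimethylpent-3-ene-1,5-diol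
Conditions: LiAlH4, Et2O, 0 °C
Reagents that add atoms: none
Why: Hydride reduction opens the lactone to the (Z)-diol, separating an allylic alcohol (C6) from a neopentyl alcohol (C10).

Step 10
Reactants: 12 diol
Product: 13 (2Z,4R)-4-({[tert-butyl(dimethyl)silyl]oxy}methyl)-5-hydroxy-3,4-dimethylpent-2-en-1-yl acetate
Conditions: AcCl (1.05 equiv), 2,4,6-collidine, CH2Cl2, −78 °C
Reagents that add atoms: acetyl chloride, CC(Cl)=O
Why: Kinetic acylation should take place at the unhindered allylic primary hydroxyl and not at the neopentyl one next to the quaternary carbon.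

Step 11
Reactants: 13 allylic acetate; 14 2-methylcyclopentane-1,3-dione
Product: 15 2-[(2Z,4R)-4-({[tert-butyl(dimethyl)silyl]oxy}methyl)-5-hydroxy-3,4-dimethylpent-2-en-1-yl]-2-methylcyclopentane-1,3-dione
Conditions: Pd(PPh3)4 (5 mol %), Et3N, THF, 40 °C
Reagents that add atoms: none
Why: Tsuji–Trost allylic alkylation: the soft dione enolate attacks the unhindered C6 terminus of the π-allylpalladium complex, and the Z geometry should survive because syn–anti isomerisation would need a tertiary σ-allyl at C8.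

Step 12
Reactants: 15 dione
Product: 16 (2R,3R)-2-[(2Z,4R)-4-({[tert-butyl(dimethyl)silyl]oxy}methyl)-5-hydroxy-3,4-dimethylpent-2-en-1-yl]-3-hydroxy-2-methylcyclopentan-1-one
Conditions: RuCl(p-cymene)[(R,R)-TsDPEN] (1 mol %), HCO2H/Et3N (5:2), CH2Cl2, 23 °C
Reagents that add atoms: none
Why: Noyori-type asymmetric transfer hydrogenation desymmetrises the 2,2-disubstituted dione: the catalyst selects one diastereotopic carbonyl (fixing quaternary C5; the catalyst antipode would be used if the sense proved opposite) and hydride adds anti to the side chain, leaving C1 as the ketone.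

Step 13
Reactants: 16 keto diol
Product: 17 (2S,3Z)-2-({[tert-butyl(dimethyl)silyl]oxy}methyl)-5-[(1R,2R)-2-hydroxy-1-methyl-5-oxocyclopentyl]-2,3-dimethylpent-3-enal
Conditions: TEMPO (10 mol %), PhI(OAc)2, CH2Cl2, 23 °C
Reagents that add atoms: none
Why: Oxoammonium-mediated oxidation is selective for the primary alcohol over the hindered secondary carbinol and stops at the non-enolisable aldehyde (C10).

Step 14
Reactants: 17 hydroxy aldehyde
Product: 18 (2S,3Z)-5-[(1R,2R)-2-{[tert-butyl(dimethyl)silyl]oxy}-1-methyl-5-oxocyclopentyl]-2-({[tert-butyl(dimethyl)silyl]oxy}methyl)-2,3-dimethylpent-3-enal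
Conditions: TBSOTf, 2,6-lutidine, CH2Cl2, −78 °C
Reagents that add atoms: tert-butyldimethylsilyl trifluoromethanesulfonate, CC(C)(C)[Si](C)(C)OS(=O)(=O)C(F)(F)F
Why: Silylation of the C4 hydroxyl prevents retro-aldol cleavage and O–H interference in the diazo chemistry; the aldehyde has no α-hydrogen and is inert.

Step 15
Reactants: 18 keto aldehyde
Product: 19 N-(tert-butyldimethylsilyl) hydrazone of 18 at C10
Conditions: TBSNHNHTBS, Sc(OTf)3 (1 mol %), CH2Cl2, 23 °C
Reagents that add atoms: 1,2-bis(tert-butyldimethylsilyl)hydrazine, CC(C)(C)[Si](C)(C)NN[Si](C)(C)C(C)(C)C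
Why: Lewis-acid-catalysed condensation occurs at the aldehyde and not at the hindered α-quaternary ketone, giving a storable N-silyl hydrazone that releases the diazoalkane on oxidation at low temperature.

Step 16
Reactants: 19 N-silyl hydrazone
Product: 21 trans-decalone 1-ketone with 4α-OTBS and 9α-CH2OTBS, via diazoalkane 20 (not isolated)
Conditions: PhIF2, 2-chloropyridine, CH2Cl2, −78 °C; then Sc(OTf)3 (10 mol %), −78 to −20 °C; then DBU, 23 °C
Reagents that add atoms: none
Why: Proposed new method: PhIF2 oxidises the N-silyl hydrazone at −78 °C to the neopentyl diazoalkane 20, whose diazo carbon C10 adds to the Sc(OTf)3-activated C1 carbonyl (7-exo-trig) to give a bicyclic β-oxido diazonium ion, and anti-periplanar 1,2-shift of the quaternary C5 from C1 to C10 with loss of N2 inserts C10 into the C1–C5 bond. The closest known reactions are the Lewis-acid-catalysed diazoalkane–ketone ring homologation (Tiffeneau–Demjanov type) and the intramolecular Schmidt reaction of ketones bearing an azide on an α-tether, which gives fused rings by the same shift. Ring A forms by one-carbon expansion of the cyclopentanone (C1–C2–C3–C4–C5 becomes C1–C2–C3–C4–C5–C10), and ring B forms in the same event by contraction of the transient seven-membered adduct to the cyclohexene C5–C6–C7=C8–C9–C10. C5 migrates with retention and C9 is untouched; the only new stereocentre, C10, is formed with inversion at the diazonium carbon from the adduct that keeps N2 pseudo-equatorial and C9 anti to C2, which leads to the trans fusion, and because C10 is α to the C1 ketone the DBU treatment lets any cis epimer equilibrate to the trans-decalone, which is expected to be the more stable. The step needs C5 rather than C2 to migrate (C2 would give a bridged ketone) and needs carbonyl addition to outrun dipolar cycloaddition of the diazo group onto C7=C8; the first is secured by the pseudo-equatorial diazonium imposed by the Z-alkene tether between two quaternary carbons, the second by generating the diazoalkane at −78 °C and adding the Lewis acid before warming.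

Step 17
Reactants: 21 trans-decalone
Product: 22 1α-alcohol (4α-OTBS, 7-ene, 9α-CH2OTBS, 10α-H)
Conditions: Li, NH3(l)/THF, t-BuOH, −78 °C; NH4Cl
Reagents that add atoms: none
Why: Dissolving-metal reduction gives the thermodynamically preferred equatorial 1α-alcohol, since the axial 1β-epimer would clash with both axial methyl groups C19 and C20, while silyl ethers and the isolated alkene are inert.

Step 18
Reactants: 22 1α-alcohol
Product: 23 1α-acetate (4α-OTBS, 7-ene, 9α-CH2OTBS)
Conditions: Ac2O, pyridine, DMAP (cat.), CH2Cl2, 23 °C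
Reagents that add atoms: acetic anhydride, CC(=O)OC(C)=O
Why: Nucleophile-catalysed acylation installs the first of the target acetates and protects C1 during the oxidations.

Step 19
Reactants: 23 1α-acetate
Product: 24 7-en-6-one (1α-OAc, 4α-OTBS, 9α-CH2OTBS)
Conditions: Rh2(cap)4 (cap = caprolactamate, 1 mol %), t-BuOOH, CH2Cl2, 40 °C
Reagents that add atoms: tert-butyl hydroperoxide, CC(C)(C)OO
Why: Dirhodium-catalysed allylic C–H oxidation with the hydroperoxide converts the only allylic ring methylene (C6) into the ketone, giving the enone C6(=O)–C7=C8.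

Step 20
Reactants: 24 enone
Product: 25 7α,8α-dihydroxy-6-ketone (8β-CH3)
Conditions: OsO4 (5 mol %), NMO, citric acid, t-BuOH/H2O, 23 °C
Reagents that add atoms: 4-methylmorpholine N-oxide, C[N+]1([O-])CCOCC1; water, O
Why: Syn-dihydroxylation should occur from the α-face because the β-face of C7=C8 is screened by the axial methyl groups C19 and C20, setting C7 (α-OH) and C8 (α-OH, β-methyl) together.

Step 21
Reactants: 25 diol ketone
Product: 26 7α-(2-methylpropanoyloxy)-8α-hydroxy-6-ketone
Conditions: i-PrCOCl, pyridine, DMAP (cat.), CH2Cl2, 0 °C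
Reagents that add atoms: 2-methylpropanoyl chloride, CC(C)C(Cl)=O
Why: Acylation distinguishes the secondary C7 hydroxyl from the tertiary C8 hydroxyl, placing the isobutyrate at the only position where it is needed.

Step 22
Reactants: 26 α-acyloxy ketone
Product: 27 6β-alcohol (7α-isobutyrate, 8α-OH)
Conditions: Me4NBH(OAc)3, MeCN/AcOH, −20 °C
Reagents that add atoms: none
Why: Evans–Saksena hydroxyl-directed reduction: the axial 8α-hydroxyl binds the borohydride and delivers hydride to the α-face of C6, giving the equatorial 6β-alcohol (1,3-anti to the C8 hydroxyl).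

Step 23
Reactants: 27 6β-alcohol
Product: 28 1α,6β-diacetate 7α-isobutyrate bis-silyl ether
Conditions: Ac2O, pyridine, DMAP, CH2Cl2, 40 °C
Reagents that add atoms: acetic anhydride, CC(=O)OC(C)=O
Why: The secondary 6β-hydroxyl is acetylated while the hindered tertiary C8 hydroxyl is left free, as in the target.

Step 24
Reactants: 28 bis-silyl ether
Product: 29 4α,11-diol
Conditions: HF·pyridine, THF/pyridine, 0 to 23 °C
Reagents that add atoms: none
Why: Fluoride-mediated desilylation frees the C4 and C11 hydroxyls without ester cleavage or acyl migration.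

Step 25
Reactants: 29 diol
Product: 30 4-keto 11-aldehyde
Conditions: Dess–Martin periodinane, CH2Cl2, 23 °C
Reagents that add atoms: none
Why: Hypervalent-iodine oxidation converts the secondary alcohol into the C4 ketone and the primary one into the C11 aldehyde under neutral conditions that spare the tertiary alcohol and avoid retro-aldol cleavage.

Step 26
Reactants: 31 2-methylidenepropane-1,3-diol
Product: 32 2-({[tert-butyl(dimethyl)silyl]oxy}methyl)prop-2-en-1-ol
Conditions: NaH (1.0 equiv), TBSCl, THF, 0 °C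
Reagents that add atoms: tert-butyl(chloro)dimethylsilane, CC(C)(C)[Si](C)(C)Cl
Why: Monosilylation of the symmetrical diol through its sparingly soluble monosodium alkoxide.

Step 27
Reactants: 32 mono-silyl ether
Product: 33 tert-butyl(dimethyl){[2-(4,4,5,5-tetramethyl-1,3,2-dioxaborolan-2-ylmethyl)prop-2-en-1-yl]oxy}silane
Conditions: B2pin2, [Pd(MeCN)4](BF4)2 (5 mol %), DMSO/MeOH, 50 °C
Reagents that add atoms: bis(pinacolato)diboron, CC1(C)OB(OC1(C)C)B1OC(C)(C)C(C)(C)O1
Why: Palladium-catalysed borylation of the allylic alcohol through a symmetrical π-allyl intermediate gives the allylboronate.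

Step 28
Reactants: 30 keto aldehyde; 33 allylboronate
Product: 34 (11R)-homoallylic alcohol with C12–C13(=CH2)–C16H2OTBS chain
Conditions: (R)-TRIP [(R)-3,3′-bis(2,4,6-triisopropylphenyl)-1,1′-binaphthyl-2,2′-diyl hydrogen phosphate] (10 mol %), 4 Å MS, toluene, −30 °C; aqueous work-up
Reagents that add atoms: none
Why: Chiral-phosphoric-acid-catalysed allylboration through a closed six-membered transition state: the catalyst selects the aldehyde face ((R)-catalyst expected to give 11R by analogy with simple aldehydes) and the hindered C4 ketone is not attacked.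

Step 29
Reactants: 34 homoallylic alcohol
Product: 35 11-acetate
Conditions: Ac2O, pyridine, DMAP, CH2Cl2, 23 °C
Reagents that add atoms: acetic anhydride, CC(=O)OC(C)=O
Why: Acylation of the secondary C11 hydroxyl completes the triacetate pattern; the tertiary C8 hydroxyl remains free.

Step 30
Reactants: 35 ketone
Product: 36 4(18)-methylene compound
Conditions: Zn, CH2Br2, TiCl4, THF/CH2Cl2, 0 to 23 °C
Reagents that add atoms: dibromomethane, BrCBr
Why: Takai–Lombardo methylenation converts the hindered C4 ketone into the exocyclic alkene with a non-basic reagent that leaves esters untouched.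

Step 31
Reactants: 36 silyl ether
Product: 37 C16 allylic alcohol
Conditions: HF·pyridine, THF, 0 °C
Reagents that add atoms: none
Why: Desilylation of the primary allylic silyl ether under conditions that keep the four esters in place.

Step 32
Reactants: 37 allylic alcohol; 38 acryloyl chloride
Product: 39 C16 acrylate
Conditions: Et3N, CH2Cl2, −78 °C
Reagents that add atoms: none
Why: Acylation of the primary allylic hydroxyl in preference to the tertiary C8 hydroxyl supplies C14 and C15.

Step 33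
Reactants: 39 acrylate
Product: 40 CNP0266716.2 (target)
Conditions: second-generation Grubbs catalyst RuCl2(=CHPh)(PCy3)(H2IMes) (10 mol %), CH2Cl2, 40 °C
Reagents that add atoms: none
Why: Ring-closing metathesis between the acrylate and the 1,1-disubstituted C13 alkene closes the butenolide (forms C13=C14); the hindered exocyclic C4=C18 alkene should not take part.

**Compound list**
1 | 3-methylbut-3-en-2-one | CC(=O)C(C)=C | starting material
2 | triethyl phosphonoacetate | CCOC(=O)CP(=O)(OCC)OCC | starting material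
3 | ethyl (2E)-3,4-dimethylpenta-2,4-dienoate | CCOC(=O)/C=C(\C)C(C)=C | intermediate
4 | (2E)-3,4-dimethylpenta-2,4-dien-1-ol | OC/C=C(\C)C(C)=C | intermediate
5 | [(2S,3S)-3-methyl-3-(prop-1-en-2-yl)oxiran-2-yl]methanol | C=C(C)[C@]1(C)O[C@H]1CO | intermediate
6 | tert-butyl(dimethyl){[(2S,3S)-3-methyl-3-(prop-1-en-2-yl)oxiran-2-yl]methoxy}silane | C=C(C)[C@]1(C)O[C@H]1CO[Si](C)(C)C(C)(C)C | intermediate
7 | (2S)-2-({[tert-butyl(dimethyl)silyl]oxy}methyl)-2,3-dimethylbut-3-enal | C=C(C)[C@@](C=O)(C)CO[Si](C)(C)C(C)(C)C | intermediate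
8 | (2S)-2-({[tert-butyl(dimethyl)silyl]oxy}methyl)-2,3-dimethylbut-3-enoic acid | C=C(C)[C@@](C(=O)O)(C)CO[Si](C)(C)C(C)(C)C | intermediate
9 | allyl bromide (3-bromoprop-1-ene) | C=CCBr | starting material
10 | prop-2-en-1-yl (2S)-2-({[tert-butyl(dimethyl)silyl]oxy}methyl)-2,3-dimethylbut-3-enoate | C=C(C)[C@@](C(=O)OCC=C)(C)CO[Si](C)(C)C(C)(C)C | intermediate
11 | (3S)-3-({[tert-butyl(dimethyl)silyl]oxy}methyl)-3,4-dimethyl-3,6-dihydro-2H-pyran-2-one | O=C1OCC=C(C)[C@@]1(C)CO[Si](C)(C)C(C)(C)C | intermediate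
12 | (2R,3Z)-2-({[tert-butyl(dimethyl)silyl]oxy}methyl)-2,3-dimethylpent-3-ene-1,5-diol | OC/C=C(C)\[C@](C)(CO)CO[Si](C)(C)C(C)(C)C | intermediate
13 | (2Z,4R)-4-({[tert-butyl(dimethyl)silyl]oxy}methyl)-5-hydroxy-3,4-dimethylpent-2-en-1-yl acetate | CC(=O)OC/C=C(C)\[C@](C)(CO)CO[Si](C)(C)C(C)(C)C | intermediate
14 | 2-methylcyclopentane-1,3-dione | CC1C(=O)CCC1=O | starting material
15 | 2-[(2Z,4R)-4-({[tert-butyl(dimethyl)silyl]oxy}methyl)-5-hydroxy-3,4-dimethylpent-2-en-1-yl]-2-methylcyclopentane-1,3-dione | CC1(C/C=C(C)\[C@](C)(CO)CO[Si](C)(C)C(C)(C)C)C(=O)CCC1=O | intermediate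
16 | (2R,3R)-2-[(2Z,4R)-4-({[tert-butyl(dimethyl)silyl]oxy}methyl)-5-hydroxy-3,4-dimethylpent-2-en-1-yl]-3-hydroxy-2-methylcyclopentan-1-one | O=C1CC[C@@H](O)[C@@]1(C)C/C=C(C)\[C@](C)(CO)CO[Si](C)(C)C(C)(C)C | intermediate
17 | (2S,3Z)-2-({[tert-butyl(dimethyl)silyl]oxy}methyl)-5-[(1R,2R)-2-hydroxy-1-methyl-5-oxocyclopentyl]-2,3-dimethylpent-3-enal | O=C1CC[C@@H](O)[C@@]1(C)C/C=C(C)\[C@](C)(C=O)CO[Si](C)(C)C(C)(C)C | intermediate
18 | (2S,3Z)-5-[(1R,2R)-2-{[tert-butyl(dimethyl)silyl]oxy}-1-methyl-5-oxocyclopentyl]-2-({[tert-butyl(dimethyl)silyl]oxy}methyl)-2,3-dimethylpent-3-enal | O=C1CC[C@@H](O[Si](C)(C)C(C)(C)C)[C@@]1(C)C/C=C(C)\[C@](C)(C=O)CO[Si](C)(C)C(C)(C)C | intermediate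
19 | (E)-N-(tert-butyldimethylsilyl) hydrazone of 18 at C10 | O=C1CC[C@@H](O[Si](C)(C)C(C)(C)C)[C@@]1(C)C/C=C(C)\[C@](C)(/C=N/N[Si](C)(C)C(C)(C)C)CO[Si](C)(C)C(C)(C)C | intermediate
20 | diazoalkane (C10 diazomethyl analogue of 18) | O=C1CC[C@@H](O[Si](C)(C)C(C)(C)C)[C@@]1(C)C/C=C(C)\[C@](C)(C=[N+]=[N-])CO[Si](C)(C)C(C)(C)C | intermediate
21 | trans-decalone: C1 ketone, 4α-OTBS, 5β-CH3, 7-ene with 8-CH3, 9β-CH3, 9α-CH2OTBS, 10α-H | CC(C)(C)[Si](C)(C)O[C@@H]1CCC(=O)[C@@H]2[C@]1(C)CC=C(C)[C@@]2(C)CO[Si](C)(C)C(C)(C)C | intermediate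
22 | 1α-alcohol of 21 | CC(C)(C)[Si](C)(C)O[C@@H]1CC[C@H](O)[C@@H]2[C@]1(C)CC=C(C)[C@@]2(C)CO[Si](C)(C)C(C)(C)C | intermediate
23 | 1α-acetate of 22 | CC(C)(C)[Si](C)(C)O[C@@H]1CC[C@H](OC(C)=O)[C@@H]2[C@]1(C)CC=C(C)[C@@]2(C)CO[Si](C)(C)C(C)(C)C | intermediate
24 | 7-en-6-one: 1α-OAc, 4α-OTBS, 9α-CH2OTBS | CC(C)(C)[Si](C)(C)O[C@@H]1CC[C@H](OC(C)=O)[C@@H]2[C@]1(C)C(=O)C=C(C)[C@@]2(C)CO[Si](C)(C)C(C)(C)C | intermediate
25 | 7α,8α-dihydroxy-6-ketone (8β-CH3) | CC(C)(C)[Si](C)(C)O[C@@H]1CC[C@H](OC(C)=O)[C@@H]2[C@]1(C)C(=O)[C@@H](O)[C@@](C)(O)[C@@]2(C)CO[Si](C)(C)C(C)(C)C | intermediate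
26 | 7α-(2-methylpropanoyloxy)-8α-hydroxy-6-ketone | CC(C)(C)[Si](C)(C)O[C@@H]1CC[C@H](OC(C)=O)[C@@H]2[C@]1(C)C(=O)[C@@H](OC(=O)C(C)C)[C@@](C)(O)[C@@]2(C)CO[Si](C)(C)C(C)(C)C | intermediate
27 | 6β-alcohol (7α-isobutyrate, 8α-OH) | CC(C)(C)[Si](C)(C)O[C@@H]1CC[C@H](OC(C)=O)[C@@H]2[C@]1(C)[C@H](O)[C@@H](OC(=O)C(C)C)[C@@](C)(O)[C@@]2(C)CO[Si](C)(C)C(C)(C)C | intermediate
28 | 1α,6β-diacetate 7α-isobutyrate, 4α,11-bis-OTBS | CC(C)(C)[Si](C)(C)O[C@@H]1CC[C@H](OC(C)=O)[C@@H]2[C@]1(C)[C@H](OC(C)=O)[C@@H](OC(=O)C(C)C)[C@@](C)(O)[C@@]2(C)CO[Si](C)(C)C(C)(C)C | intermediate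
29 | 4α,11-diol | O[C@@H]1CC[C@H](OC(C)=O)[C@@H]2[C@]1(C)[C@H](OC(C)=O)[C@@H](OC(=O)C(C)C)[C@@](C)(O)[C@@]2(C)CO | intermediate
30 | 4-keto 11-aldehyde | O=C1CC[C@H](OC(C)=O)[C@@H]2[C@]1(C)[C@H](OC(C)=O)[C@@H](OC(=O)C(C)C)[C@@](C)(O)[C@@]2(C)C=O | intermediate
31 | 2-methylidenepropane-1,3-diol | C=C(CO)CO | starting material
32 | 2-({[tert-butyl(dimethyl)silyl]oxy}methyl)prop-2-en-1-ol | C=C(CO)CO[Si](C)(C)C(C)(C)C | intermediate
33 | tert-butyl(dimethyl){[2-(4,4,5,5-tetramethyl-1,3,2-dioxaborolan-2-ylmethyl)prop-2-en-1-yl]oxy}silane | C=C(CB1OC(C)(C)C(C)(C)O1)CO[Si](C)(C)C(C)(C)C | intermediate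
34 | (11R)-homoallylic alcohol: 4-ketone, C12H2–C13(=CH2)–C16H2OTBS | O=C1CC[C@H](OC(C)=O)[C@@H]2[C@]1(C)[C@H](OC(C)=O)[C@@H](OC(=O)C(C)C)[C@@](C)(O)[C@@]2(C)[C@@H](CC(=C)CO[Si](C)(C)C(C)(C)C)O | intermediate
35 | (11R)-11-acetate of 34 | O=C1CC[C@H](OC(C)=O)[C@@H]2[C@]1(C)[C@H](OC(C)=O)[C@@H](OC(=O)C(C)C)[C@@](C)(O)[C@@]2(C)[C@@H](CC(=C)CO[Si](C)(C)C(C)(C)C)OC(C)=O | intermediate
36 | 4(18)-methylene compound | C=C1CC[C@H](OC(C)=O)[C@@H]2[C@]1(C)[C@H](OC(C)=O)[C@@H](OC(=O)C(C)C)[C@@](C)(O)[C@@]2(C)[C@@H](CC(=C)CO[Si](C)(C)C(C)(C)C)OC(C)=O | intermediate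
37 | C16 allylic alcohol | C=C1CC[C@H](OC(C)=O)[C@@H]2[C@]1(C)[C@H](OC(C)=O)[C@@H](OC(=O)C(C)C)[C@@](C)(O)[C@@]2(C)[C@@H](CC(=C)CO)OC(C)=O | intermediate
38 | acryloyl chloride | C=CC(Cl)=O | starting material
39 | C16 acrylate | C=C1CC[C@H](OC(C)=O)[C@@H]2[C@]1(C)[C@H](OC(C)=O)[C@@H](OC(=O)C(C)C)[C@@](C)(O)[C@@]2(C)[C@@H](CC(=C)COC(=O)C=C)OC(C)=O | intermediate
40 | CNP0266716.2, (1S,5S,6S,7R,8S,9R,10R,11R): 1α,6β,11-triacetoxy-8α-hydroxy-7α-(2-methylpropanoyloxy)-4(18)-methylene decalin with 15,16-butenolide | C=C1CC[C@H](OC(C)=O)[C@@H]2[C@]1(C)[C@H](OC(C)=O)[C@@H](OC(=O)C(C)C)[C@@](C)(O)[C@@]2(C)[C@@H](CC1=CC(=O)OC1)OC(C)=O | target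

**Totals and risks**
Total step count: 33. Longest linear sequence: 31 steps (steps 1–25 and 28–33); steps 26–27 form a two-step side branch.

Most likely to fail:

1. Step 16. The diazoalkane may be consumed before it reaches the ketone (dipolar cycloaddition onto C7=C8 or carbene-type decomposition). The wrong α-carbon (C2) may migrate, or the adduct may collapse to an epoxide. The ring fusion may also not equilibrate to trans. The fallback uses known chemistry, sets out from 18 and comes back at 21. SmI2-mediated ketyl–aldehyde pinacol cyclisation (SmI2, THF/t-BuOH, −78 °C) should join C1 and C10 to give the seven-membered cis-diol F1. Mesylation of the secondary C10 hydroxyl (MsCl, Et3N, CH2Cl2, 0 °C) gives the mesylate F2. Et3Al (CH2Cl2, −78 °C) then triggers the semipinacol 1,2-shift of C5 from C1 to C10 with loss of mesylate, giving 21.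

2. Step 17. The medium is strongly basic, so the C10 centre may epimerise, and the equatorial/axial ratio at C1 may be poor. The fallback sets out from 21 and comes back at 23. NaBH4/CeCl3 (MeOH, −40 °C) should attack the open α-face to give the axial 1β-alcohol F3. Mitsunobu inversion with acetic acid (PPh3, DIAD, toluene, 0 to 23 °C) then gives the 1α-acetate 23 directly.

3. Step 19. Allylic C–H oxidation at the neopentyl C6 may be sluggish or unselective (attack at the C17 methyl, mixed peroxides, alkene transposition). The fallback sets out from 23 and comes back at 24. mCPBA (CH2Cl2, 0 °C) should give the 7α,8α-epoxide F4 from the open α-face. Opening at C7 with PhSeNa ((PhSe)2, NaBH4, EtOH, reflux) gives the hydroxy selenide F5. H2O2 oxidation and selenoxide syn-elimination towards C6 give the tertiary allylic alcohol F6. Pyridinium chlorochromate, C5H5NH[CrO3Cl] (CH2Cl2, 23 °C), then effects the oxidative 1,3-transposition (Babler–Dauben) to enone 24.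

**Further compounds**
F1 | step 16 | cis-diol from pinacol cyclisation of 18 (C1 tertiary and C10 secondary carbinols, bicyclo[5.3.0] skeleton) | O[C@]12CC[C@@H](O[Si](C)(C)C(C)(C)C)[C@@]1(C)CC=C(C)[C@@](C)(CO[Si](C)(C)C(C)(C)C)[C@@H]2O
F2 | step 16 | C10 mesylate of F1 | O[C@]12CC[C@@H](O[Si](C)(C)C(C)(C)C)[C@@]1(C)CC=C(C)[C@@](C)(CO[Si](C)(C)C(C)(C)C)[C@@H]2OS(C)(=O)=O
F3 | step 17 | 1β-alcohol (C1 epimer of 22) | CC(C)(C)[Si](C)(C)O[C@@H]1CC[C@@H](O)[C@@H]2[C@]1(C)CC=C(C)[C@@]2(C)CO[Si](C)(C)C(C)(C)C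
F4 | step 19 | 7α,8α-epoxide of 23 | CC(C)(C)[Si](C)(C)O[C@@H]1CC[C@H](OC(C)=O)[C@@H]2[C@]1(C)C[C@H]3O[C@@]3(C)[C@@]2(C)CO[Si](C)(C)C(C)(C)C
F5 | step 19 | 7β-phenylselanyl-8α-ol | CC(C)(C)[Si](C)(C)O[C@@H]1CC[C@H](OC(C)=O)[C@@H]2[C@]1(C)C[C@H]([Se]c3ccccc3)[C@@](C)(O)[C@@]2(C)CO[Si](C)(C)C(C)(C)C
F6 | step 19 | 6-en-8α-ol (tertiary allylic alcohol) | CC(C)(C)[Si](C)(C)O[C@@H]1CC[C@H](OC(C)=O)[C@@H]2[C@]1(C)C=C[C@@](C)(O)[C@@]2(C)CO[Si](C)(C)C(C)(C)C
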